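A straight line through the early Q readings misleads: Q stands two steps behind G, through J, so it grows with the square of the time and looks dead for hours, a lag or induction period.

all flasks: Z 10 mM

| flask | E | L | D | temperature | remark | time |
|---|---|---|---|---|---|---|
| cedar | 2.5 equiv | 0.70 equiv | 1 equiv | 10 °C | run made earlier |  |
| ash | 2.5 equiv | 0.47 equiv | 1 equiv | 25 °C | run made earlier |  |
| alder | 2.5 equiv | 1 equiv | 1 equiv | 10 °C | run made earlier |  |
| elm | 1.2 equiv | 0.70 equiv | 1 equiv | 25 °C | run made earlier |  |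
| Sunday's | 2.50 equiv | 0.700 equiv | 1.00 equiv (fed, over 12 h) | 25 °C | all else is in the flask from the start; the feed brings no volume worth counting | 15 h |
| Wednesday's | 2.50 equiv | 0.700 equiv | 1.00 equiv | 25 °C | everything together at the start | 15 h |
| Friday's | 2.50 equiv | 0.700 equiv (fed, over 12 h) | 1.00 equiv | 25 °C | all else is in the flask from the start; the feed brings no volume worth counting | 15 h |
| Monday's | 2.50 equiv | 0.700 equiv | 1.00 equiv (fed, over 12 h) |  | the addition at −15 °C, then warmed to 25 °C; the feed brings no volume worth counting | 15 h |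

| run | time / h | Q / % | X / % |
|---|---|---|---|
| cedar | 1.00 | 0 | 0.3 |
| cedar | 3.00 | 0 | 0.8 |
| cedar | 5.00 | 0.3 | 0.7 |
| cedar | 8.00 | 0 | 2.7 |
| cedar | 10.0 | 0.1 | 2.6 |
| cedar | 15.0 | 0.5 | 3.0 |
| cedar | 20.0 | 0 | 4.9 |
| ash | 1.00 | 0.1 | 0.3 |
| ash | 3.00 | 1.1 | 2.0 |
| ash | 5.00 | 0 | 5.2 |
| ash | 8.00 | 0 | 5.1 |
| ash | 10.0 | 0.3 | 8.1 |
| ash | 15.0 | 0.1 | 7.9 |
| ash | 20.0 | 1.4 | 5.9 |
| alder | 2.00 | 2.2 | 0.4 |
| alder | 6.00 | 0.8 | 0.6 |
| alder | 10.0 | 0 | 0.9 |
| alder | 15.0 | 0.6 | 3.1 |
| alder | 20.0 | 0 | 4.2 |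
| alder | 30.0 | 1.4 | 5.2 |
| alder | 40.0 | 2.7 | 6.2 |
| elm | 1.50 | 0.4 | 0.3 |
| elm | 5.00 | 0 | 4.6 |
| elm | 8.00 | 0.8 | 9.4 |
| elm | 12.0 | 1.1 | 13.2 |
| elm | 20.0 | 3.7 | 16.3 |

(scatter of a reading: 1 percentage point)

- in percentages every species weighs as the Z in it: one X counts as two
- steps that have been proposed: L + G -> J; D + J -> Q; Z + E -> G; Z + G -> X

* the flask that comes out highest in share of Q in Q plus X, or "all alike" when all lie within 1.5 percentage points (Sunday's / Wednesday's / Friday's / Monday's / all alike)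
* share of Q in Q plus X at the end, Sunday's
* share of Q in Q plus X at the end, Wednesday's
* share of Q in Q plus X at the end, Friday's
* share of Q in Q plus X at the end, Monday's

I held G, L and D steady and integrated twice: the fraction of the charge in Q is 0.5 times the square of (time over τ) times whatever is not in X. Elm has the L, D and temperature of Wednesday's, and its last readings, Q 3.7% and X 16.3% at 20.0 h, give τ = 67.3 h. This is my chain time, the mean life of the two slow steps taken together, and it carries the scatter of 1 percentage point. Set against it stands the time a flask has for the chain.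

Ash has the E and temperature of Wednesday's, and its X from 10.0 h on averages 7.30%. Wednesday's has its full 15 h, so I reckoned Q 2.31% and a share of 24.0%. The same integral with D rising steadily shortens Sunday's time to 13.3 h, a share of 19.9%. With L rising, Friday's time is 9.64 h, a share of 11.5%. Monday's I allowed the 3.00 h after the cold stretch and took its X from the ash reading at 3.00 h, 2.0%, which gives Q 0.0975% and a share of 4.65%. So I put Wednesday's highest.

The forecast also named Wednesday's, but with lower shares for the first three: 15%, 18%, 9% and 5% in the order asked, on the ground that “Q appears late, only a few percent, with a clear lag”.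

The flasks gave 21.7%, 24.7%, 14.6% and 1.77% in that order, so Wednesday's came out highest.

    L + G → J (k = 0.0320 L mol⁻¹ min⁻¹, Ea = 53.0 kJ mol⁻¹)
    D + J → Q (k = 0.0520 L mol⁻¹ min⁻¹, Ea = 70.0 kJ mol⁻¹)
    Z + E → G (k = 0.310 L mol⁻¹ min⁻¹, Ea = 68.0 kJ mol⁻¹)
    Z + G → X (k = 0.0490 L mol⁻¹ min⁻¹, Ea = 73.0 kJ mol⁻¹)
    (constants at 25 °C)

Monday's ended with G 66.0%, and its 3.00 h over τ gives Q 0.0656%, where the flask held 0.0659%. The neighbour, Monday's with 10.0 equiv of E, ended with G 94.6%, so the same reckoning gives Q 0.0940%. That flask held Q 0.143% beside X 1.60%, a share of 8.23%.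

All runs stem from a simulated flask for an exercise.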